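Readings and results are simulated with made-up constants.

The amounts in the earlier runs stopped moving early: after 1.00 min, product and starting material stood level within their scatter of 0.5 percentage points.

| flask | solid substrate | free catalyst | remark | time |
|---|---|---|---|---|
| dusk | 1 M | 2.5 mM | run made earlier |  |
| noon | 1 M | 10 mM | run made earlier |  |
| dawn | 0.50 M | 5 mM | run made earlier |  |
| flask | 1.0 M | 5.0 mM |  | 3.0 min |

| run | time / min | product / % | starting material / % |
|---|---|---|---|
| dusk | 0.333 | 2.4 | 11.1 |
| dusk | 0.667 | 3.2 | 10.4 |
| dusk | 1.00 | 3.8 | 10.9 |
| dusk | 1.33 | 3.7 | 11.2 |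
| dusk | 1.50 | 4.1 | 10.6 |
| dusk | 2.00 | 3.8 | 11.7 |
| dusk | 2.50 | 3.2 | 10.8 |
| noon | 0.200 | 7.6 | 10.5 |
| noon | 0.333 | 11.2 | 10.1 |
| noon | 0.417 | 11.6 | 10.2 |
| noon | 0.667 | 12.8 | 10.9 |
| noon | 1.00 | 14.4 | 11.6 |
| noon | 1.50 | 13.0 | 11.8 |
| noon | 2.50 | 13.8 | 10.2 |
| dawn | 0.500 | 13.0 | 21.3 |
| dawn | 1.00 | 13.7 | 22.0 |
| dawn | 1.33 | 14.2 | 22.4 |
| dawn | 2.00 | 14.8 | 21.4 |
| dawn | 2.50 | 14.1 | 22.1 |

(scatter of a reading: 0.5 percentage points)

* product at 3.0 min, in percent of the solid substrate charged
* concentration of starting material in solution at 3.0 min, in percent of saturation

- as a solid, counted per litre of solution: solid substrate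
- at the start none of the solid substrate is in solution
- starting material is what solid substrate becomes in solution
- starting material means what is dissolved; the solid is not counted in it

I froze two numbers. The dissolved [starting material] read 0.110 M in the dawn run and 0.109 M in the dusk run, from different charges, so I took it as saturation. The second came from the dawn plateau:

[product] / [free catalyst] charged = 14.1 % × 0.50 M / 5 mM = 14.1

This ratio of plateau product to free catalyst charged, the turnover number, read 13.8 in the noon run, which had 1 M of solid against the 0.50 M of the dawn run.

What would a flask short of saturation at 3.0 min need? Dissolved material and product together would have to take the whole charge of solid. In this flask they take: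

[product] = 14.1 × 5.0 mM = 7.05 % of the charge

[starting material] + [product] = 0.180 M

That is less than the 1.0 M charged, so I expected solid to remain and the solution to stay at 0.110 M. In the dawn run, also at 5 mM, product read 13.7 % at 1.00 min and 14.1 % at 2.50 min, level within the scatter, and that last reading came earlier than the asked time.

The forecast gave 7 % and 100 %, holding that “the catalyst appears to die”.

The flask gave 7.00 % of product and >99.9 % of saturation.

    solid substrate ⇌ starting material, rate k1*(cs1 - [starting material]) while solid is left; crystals form when [starting material] > cs1 (solubility = 0.110 M, k = 0.750 s⁻¹)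
    catalyst intermediate → spent catalyst (k = 0.200 s⁻¹)
    catalyst intermediate → free catalyst + product (k = 2.80 s⁻¹)
    starting material + free catalyst → catalyst intermediate (k = 17.0 L mol⁻¹ s⁻¹)

In this flask the catalyst intermediate went to product 14 times as fast as to spent catalyst at 0.0370 min, and at 3.00 min spent catalyst held >99.9 % of the catalyst charged. For a neighbour flask charged with 0.013 M of free catalyst, otherwise as here, 14.1 turnovers reckoned to 18.3 % of the solid charged, and dissolved material plus product came to 0.293 M, less than the 1.0 M charged. That neighbour gave 18.2 % of product, with 81 % of its charge still there, solid or dissolved.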